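The numbers in the tables were computed from invented constants, noise included.

I start with one small step: a division on the last larch reading. First, here is what stands before me.

- larch: left-handed substrate 0.32 M; right-handed substrate 0.32 M; partner 1.28 M; protic impurity 0.0128 M; precatalyst 14 mM; stray impurity 5.7 mM; run made earlier
- flask: left-handed substrate 0.64 M; partner 1.28 M; protic impurity 0.0128 M; precatalyst 14 mM; stray impurity 5.7 mM; right-handed substrate 0.64 M; time 30 h

- larch (time / h: right-handed substrate / %, left-handed substrate / %): 1.50: 49.6, 50.4; 3.00: 50.4, 50.3; 5.00: 49.9, 43.7; 6.00: 49.0, 36.3; 8.00: 46.5, 22.3; 10.0: 42.5, 11.6

(standard deviation of a reading: 0.5 percentage points)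

- free catalyst is single-handed; left-handed substrate and right-handed substrate are mirror images of each other, charged as a racemate, each of them at the stated concentration
- what was read earlier has a scatter of 0.5 percentage points, one standard deviation

- whether the excess of right-handed substrate over left-handed substrate among what is left of the two reaches 80% by 30 h (yes / no)
- the highest excess of right-handed substrate over left-handed substrate among what is left of the two up to 30 h

Suppose both substrates meet the same catalyst and partner and each goes in proportion to its own concentration. Then the fraction of its own charge left of left-handed substrate, l, equals the same fraction of right-handed substrate, r, raised to a power s. At 10.0 h in larch these fractions are 23.2% and 85.0%, so s reads 8.99. This selectivity factor, the ratio of the logarithms of the two fractions left, is a reading under a scatter of 0.5 percentage points.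

In the flask, an excess of 80% needs r to fall to 76.0%, which means 57.8% of the two substrates reacted. That takes 0.740 M of partner, less than the 1.28 M charged. Between 5.00 h and 10.0 h the larch readings show substrate going at 0.0506 M h⁻¹. If the flask, charged with the same [partner], runs at that rate from 5.00 h, I expect the level near 19.6 h, sooner than the 30 h allowed.

The forecast says yes, with a top of 95%, and reasons: “The flask has the same catalyst, impurities and partner, so I assume the same induction.”

The flask gives yes, with a top of 98.4%.

    partner + free catalyst + right-handed substrate → free catalyst + right-handed product (k = 0.109 L² mol⁻² min⁻¹)
    partner + precatalyst → free catalyst + spent reagent (k = 0.00200 L mol⁻¹ min⁻¹)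
    free catalyst + stray impurity → spent catalyst (k = 864 L mol⁻¹ min⁻¹)
    partner + protic impurity → quenched reagent (k = 0.575 L mol⁻¹ min⁻¹)
    partner + free catalyst + left-handed substrate → free catalyst + left-handed product (k = 1.15 L² mol⁻² min⁻¹)

The flask passes 80% at 15.5 h, sooner than my 19.6 h, with 55.9% of the two substrates reacted against my 57.8%. I use s once more at 30.0 h, when the flask keeps 61% of its right-handed charge. Then r raised to s gives an excess of 96.2%, while the flask stands at 98.4%.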